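Solid substrate cannot react in the crystal: whatever becomes target or uncatalysed product has first to dissolve as starting material.

solid substrate 0.020 M; enzyme 0.02 mol%; time 30 h

    starting material + enzyme → target + enzyme, rate k1*[starting material]*[enzyme]/(1 + ([starting material]/Km1)) (Km1 = 32 mM, k1 = 32 M⁻¹ s⁻¹)
    starting material → uncatalysed product (k2 = 3.1 × 10⁻⁵ s⁻¹)
    solid substrate ⇌ starting material, rate k3*(cs3 - [starting material]) while solid is left; crystals form when [starting material] > cs3 (cs3 = 20 mM, k3 = 4.5 × 10⁻⁵ s⁻¹)

- zeta: doubling the solubility in step 3, all else as stated
- gamma: doubling the amount of enzyme, all else as stated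
- eta: doubling the dissolution coefficient of step 3, all else as stated

- as a solid, counted per litre of solution: solid substrate
- at the start none of the solid substrate is in solution
- run time (flask): 30 h

- target at 30 h, in percent of the solid substrate charged
- the change that raises the amount of target at 30 h, in percent of the solid substrate charged most ("none" if none brings more than 2 percentage points) (zeta / gamma / eta / none)
- amount of target at 30 h, in percent of the solid substrate charged, after zeta

Dissolved starting material in the flask has two exits, and the yield is the split between them. Two first-order constants therefore count: the background's 3.1 × 10⁻⁵ s⁻¹ and the enzyme's k_E, the pseudo-first-order constant k·c(enzyme)/(1 + c(starting material)/Km). With c(enzyme) = 0.00400 mM and no saturation, k_E is 1.28 × 10⁻⁴ s⁻¹.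

The denominator follows a curve, so one mean replaces it: the level at which dissolving balances both exits, taken with the unsaturated k_E, c̄ = 4.41 mM, less than the solubility. At that level the solid lasts about 7.92 h, shorter than the run, and k_E falls to 1.12 × 10⁻⁴ s⁻¹. The ratio is 3.63: this is the selectivity factor S, the enzyme's constant at the mean level divided by the background's. Target then takes S/(1 + S) = 78.4 %. Without saturation the split is 80.5 %, so the mean lowers the answer by 2.1 percentage points.

The forecast gives 78.5 %, 78 % after zeta, and gamma as the best change, holding that “the yield is set by the enzyme-versus-background split”. The reckoning here gives 78.4 %, about the same as the forecast's yield.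

The simulation gives 78.7 %, 77.7 % after zeta, and gamma as the change that raises the yield most, by 9.7 points, against −0.99 points for zeta and −0.77 points for eta. In this flask target stands at 78.4 % after 15.0 h. After 300 h this flask holds 78.7 %. In this flask S reads as target per uncatalysed product: 3.70 at 30.0 h, against the reckoned 3.63. The neighbouring flask with 0.005 mol% of enzyme has c(enzyme) = 0.00100 mM, c̄ = 8.33 mM and S = 0.819, hence a reckoned 45.0 %. That flask holds 46.5 % target and 53.1 % uncatalysed product at 30.0 h.

The numbers stand for no real mixture; no experiment stands behind them.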